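**Plan**

1. Retrosynthetic cuts, in order: (a) the C1=C2 alkene of the heptadienyl chain (cross-metathesis of a ring A vinyl group with a furyl 1,4-diene); (b) B-O1–B-C5 (Baeyer–Villiger); (c) B-C4–B-C5 (ring expansion of an oxaspiropentane); (d) the oxirane and the cyclopropylidene C=C; (e) A-O1–A-C5, back to (R)-linalool.
2. Enabling feature: ring B (B-O1, B-C2, B-C3, B-C4, B-C5) has a quaternary B-C5 bonded to B-O1 and to the B-C4 methylene. This is the pattern left by oxygen insertion into a 2,2-disubstituted cyclobutanone, which is what an oxirane and a cyclopropane sharing one spiro carbon give when a cyclopropane bond shifts to the other oxirane carbon.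
3. Forward order: ring A (5-exo opening of epoxylinalool), trimming of the hydroxypropyl group to acetyl, cyclopropane (Wittig), oxirane (Shi), cyclobutanone (key step), ring B (Baeyer–Villiger). The furyl diene is made separately (carboalumination, B-alkyl Suzuki coupling) and joined last by metathesis.
4. Stereochemistry: A-C2 from (R)-linalool; A-C5 from a catalyst-controlled Shi epoxidation and inversion on ring closure; B-C5 from a second Shi epoxidation, passed on by inversion in the ring expansion and retention in the Baeyer–Villiger step; 4E alkene from syn-carboalumination, 1E alkene from metathesis.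
5. Labels: ring A = tetrahydrofuran (O1, C2 quaternary, C3, C4, C5 methine); ring B = γ-lactone (O1, C2 carbonyl, C3, C4, C5 quaternary).

Key step: step 7

Remark on the chemistry: the facial sense of the two fructose-derived ketone catalysts is taken from the spiro transition-state model for trans-disubstituted and trisubstituted olefins, in which the D-series ketone gives R,R epoxides.

**Route**

Step 1
Reactants: 1 (R)-linalool
Product: 2 (3R)-5-[(2S)-3,3-dimethyloxiran-2-yl]-3-methylpent-1-en-3-ol
Conditions: 1,2:4,5-di-O-isopropylidene-β-L-erythro-2,3-hexodiulo-2,6-pyranose (L-fructose-derived Shi ketone, 0.3 equiv), KHSO5 (as Oxone), K2CO3, Bu4NHSO4 (cat), MeCN–CH2(OMe)2–aq Na2B4O7 buffer, pH 10.5, 0 °C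
Reagents that add atoms: potassium peroxymonosulfate, [K+].[O-]S(=O)(=O)OO
Why: Shi asymmetric epoxidation, in which the chiral dioxirane attacks only the electron-rich trisubstituted C6=C7 bond (the vinyl group is too poor a nucleophile and the free tertiary hydroxyl is tolerated) and the L-series catalyst is expected to deliver oxygen to the face that gives the 6S oxirane, independently of the remote C3 centre.

Step 2
Reactants: 2 (3R)-5-[(2S)-3,3-dimethyloxiran-2-yl]-3-methylpent-1-en-3-ol
Product: 3 2-[(2R,5R)-5-methyl-5-vinyltetrahydrofuran-2-yl]propan-2-ol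
Conditions: (+)-camphor-10-sulfonic acid (cat), CH2Cl2, 0 °C
Reagents that add atoms: none
Why: acid-catalysed intramolecular epoxide opening in which the tertiary hydroxyl attacks the secondary oxirane carbon in a 5-exo-tet closure with inversion, so that the 6S oxirane becomes the R-configured A-C5 carrying the hydroxypropyl group trans to vinyl, the 6-endo tetrahydropyran regioisomer being the expected minor and separable by-product.

Step 3
Reactants: 3 2-[(2R,5R)-5-methyl-5-vinyltetrahydrofuran-2-yl]propan-2-ol
Product: 5 (2R,5R)-2-methyl-5-(prop-1-en-2-yl)-2-vinyltetrahydrofuran, via phosphorodichloridate ester 4 (not isolated)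
Conditions: POCl3, pyridine, 0 °C to rt
Reagents that add atoms: none
Why: E2 dehydration of a tertiary alcohol through its dichlorophosphate, in which six methyl hydrogens compete against the single, hindered ring methine hydrogen, so that the isopropenyl isomer should predominate and neither stereocentre is touched.

Step 4
Reactants: 5 (2R,5R)-2-methyl-5-(prop-1-en-2-yl)-2-vinyltetrahydrofuran
Product: 7 1-[(2R,5R)-5-methyl-5-vinyltetrahydrofuran-2-yl]ethan-1-one, via methyloxirane 6 (not isolated)
Conditions: mCPBA (1.05 equiv), CH2Cl2, 0 °C; then H5IO6, THF–H2O, 0 °C to rt, same flask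
Reagents that add atoms: 3-chloroperoxybenzoic acid (mCPBA), O=C(OO)c1cccc(Cl)c1; water, O (the carbonyl oxygen stems from the peracid if water opens the oxirane at CH2 and from water if it opens at the quaternary carbon)
Why: Prilezhaev epoxidation followed by periodic acid cleavage of the oxirane (hydrolysis to the diol and glycol fission), in which the peracid prefers the 1,1-disubstituted isopropenyl group to the less nucleophilic vinyl group shielded by the quaternary A-C2, and loss of formaldehyde leaves the methyl ketone without touching the ring stereocentres.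

Step 5
Reactants: 7 1-[(2R,5R)-5-methyl-5-vinyltetrahydrofuran-2-yl]ethan-1-one; 8 (3-bromopropyl)triphenylphosphonium bromide
Product: 11 (2R,5R)-5-(1-cyclopropylideneethyl)-2-methyl-2-vinyltetrahydrofuran, via cyclopropyltriphenylphosphonium bromide 9 (not isolated), via cyclopropylidenetriphenylphosphorane 10 (not isolated)
Conditions: 8 (1.5 equiv), KOtBu (3.0 equiv), THF, 65 °C; then 7, rt to 50 °C
Reagents that add atoms: none
Why: Wittig olefination in which the first equivalent of base closes the three-membered ring by intramolecular alkylation, the second gives the cyclopropylidene ylide, and this ylide converts the methyl ketone into the tetrasubstituted alkylidenecyclopropane; the ylide is formed completely before the ketone is added so that no free alkoxide remains to epimerise A-C5, and no stereocentre is created.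

Step 6
Reactants: 11 (2R,5R)-5-(1-cyclopropylideneethyl)-2-methyl-2-vinyltetrahydrofuran
Product: 12 (2R)-2-methyl-2-[(2R,5R)-5-methyl-5-vinyltetrahydrofuran-2-yl]-1-oxaspiro[2.2]pentane
Conditions: 1,2:4,5-di-O-isopropylidene-β-D-erythro-2,3-hexodiulo-2,6-pyranose (D-fructose-derived Shi ketone, 0.3 equiv), KHSO5 (as Oxone), K2CO3, Bu4NHSO4 (cat), MeCN–CH2(OMe)2–aq Na2B4O7 buffer, pH 10.5, −10 to 0 °C; basic work-up, crude product used directly
Reagents that add atoms: potassium peroxymonosulfate, [K+].[O-]S(=O)(=O)OO
Why: Shi epoxidation of an alkylidenecyclopropane, in which the strained tetrasubstituted alkene is by far the most nucleophilic π bond and the basic buffer preserves the acid-labile oxaspiropentane; with the tetrahydrofuranyl group in the place of the large olefin substituent and methyl in that of the small one in the spiro transition state, the D-series catalyst is expected to place oxygen on the face that makes the oxirane carbon R.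

Step 7
Reactants: 12 (2R)-2-methyl-2-[(2R,5R)-5-methyl-5-vinyltetrahydrofuran-2-yl]-1-oxaspiro[2.2]pentane
Product: 13 (2S)-2-methyl-2-[(2R,5R)-5-methyl-5-vinyltetrahydrofuran-2-yl]cyclobutan-1-one
Conditions: Et2AlCl (1.1 equiv), CH2Cl2, −78 °C; aq KNaC4H4O6 quench
Reagents that add atoms: none
Why: Et2AlCl binds the oxirane oxygen, the C–O bond at the oxirane carbon that carries methyl and ring A lengthens with cyclopropylcarbinyl assistance, and one cyclopropane C–C bond shifts to that carbon from the face opposite the departing oxygen while the oxygen becomes the carbonyl of an aluminium-bound cyclobutanone. The closest known reaction type is the Lewis-acid rearrangement of oxaspiropentanes to cyclobutanones, a semipinacol-type 1,2-shift. The four-membered ring closes by enlargement of the cyclopropane through this 1,2-alkyl shift (three-membered to four-membered), not by an end-to-end cyclisation, and the strain of both three-membered rings is released. The new quaternary stereocentre C2 of the cyclobutanone, the future B-C5, is controlled by the configuration of the oxirane carbon, which is transferred with inversion because bond migration and C–O cleavage are concerted. The step needs ring expansion to outrun a hydride shift from the A-C5 methine, chloride opening and formation of a free cation; the aligned, electron-rich cyclopropane bond, the inductive destabilisation of an open cation by the neighbouring A-O1 and the low temperature in a non-nucleophilic medium should secure this.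

Step 8
Reactants: 13 (2S)-2-methyl-2-[(2R,5R)-5-methyl-5-vinyltetrahydrofuran-2-yl]cyclobutan-1-one
Product: 14 (5S)-5-methyl-5-[(2R,5R)-5-methyl-5-vinyltetrahydrofuran-2-yl]dihydrofuran-2(3H)-one
Conditions: 30% aq H2O2, CF3CH2OH, 0 °C to rt
Reagents that add atoms: hydrogen peroxide, OO
Why: Baeyer–Villiger oxidation in which hydrogen peroxide, activated by the fluorinated alcohol, adds to the strained ketone and the more substituted quaternary α-carbon migrates to oxygen with retention, turning cyclobutanone C2 into the S-configured B-C5, while the unactivated vinyl group is inert to this oxidant.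

Step 9
Reactants: 15 3-furaldehyde
Product: 16 3-vinylfuran
Conditions: Ph3PCH3Br, KOtBu, Et2O, 0 °C to rt; distilled and kept cold in solution
Reagents that add atoms: methyltriphenylphosphonium bromide, [Br-].C[P+](c1ccccc1)(c1ccccc1)c1ccccc1
Why: Wittig methylenation of an aromatic aldehyde with a non-stabilised ylide, a reliable transformation that creates no stereochemical element, the volatile and polymerisable product being handled in solution.

Step 10
Reactants: 17 pent-1-en-4-yne
Product: 19 (1E)-1-iodo-2-methylpenta-1,4-diene, via alkenylalane 18 (not isolated)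
Conditions: Me3Al (2 equiv), Cp2ZrCl2 (0.2 equiv), CH2Cl2, 0 °C to rt; then I2, THF, −30 to 0 °C
Reagents that add atoms: trimethylaluminium, C[Al](C)C; iodine, II
Why: Negishi zirconium-catalysed carboalumination, in which methyl and aluminium add syn across the terminal alkyne with aluminium on the terminal carbon (the isolated alkene reacts far more slowly) and iodinolysis with retention gives the E alkenyl iodide that fixes the 4E geometry of the side chain.

Step 11
Reactants: 16 3-vinylfuran; 19 (1E)-1-iodo-2-methylpenta-1,4-diene
Product: 21 3-[(3E)-4-methylhepta-3,6-dien-1-yl]furan, via alkylborane 20 (not isolated)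
Conditions: 16 (1.3 equiv), 9-BBN (1.25 equiv), THF, 0 °C to rt; then 19, PdCl2(dppf) (5 mol%), AsPh3, Cs2CO3, DMF–THF–H2O, rt
Reagents that add atoms: none
Why: anti-Markovnikov hydroboration of the vinylfuran with 9-borabicyclo[3.3.1]nonane followed by B-alkyl Suzuki–Miyaura coupling, in which the primary alkyl group is transferred to the alkenylpalladium iodide with retention of the E geometry and the borane is consumed before the iodide with its terminal alkene is introduced.

Step 12
Reactants: 14 (5S)-5-methyl-5-[(2R,5R)-5-methyl-5-vinyltetrahydrofuran-2-yl]dihydrofuran-2(3H)-one; 21 3-[(3E)-4-methylhepta-3,6-dien-1-yl]furan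
Product: 22 (5S)-5-[(2R,5R)-5-[(1E,4E)-7-(furan-3-yl)-4-methylhepta-1,4-dien-1-yl]-5-methyltetrahydrofuran-2-yl]-5-methyldihydrofuran-2(3H)-one (CNP0387598.1)
Conditions: 21 (3 equiv), second-generation Hoveyda–Grubbs catalyst (10 mol%), 1,4-benzoquinone (20 mol%), CH2Cl2, 40 °C
Reagents that add atoms: none
Why: olefin cross-metathesis in which the vinyl group on the quaternary A-C2 cannot homodimerise and pairs with the monosubstituted terminus of the diene used in excess, the trisubstituted alkene and the furan stay bystanders, ethylene is lost, and the steric demand of the quaternary carbon should make the new disubstituted alkene E under reversible conditions, benzoquinone suppressing migration of the skipped diene.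

**Compound list**

1 | (R)-linalool, (3R)-3,7-dimethylocta-1,6-dien-3-ol | C=C[C@](C)(O)CCC=C(C)C | starting material
2 | (3R)-5-[(2S)-3,3-dimethyloxiran-2-yl]-3-methylpent-1-en-3-ol | C=C[C@](C)(O)CC[C@@H]1OC1(C)C | intermediate
3 | 2-[(2R,5R)-5-methyl-5-vinyltetrahydrofuran-2-yl]propan-2-ol (hydroxypropyl trans to vinyl) | C=C[C@@]1(C)CC[C@H](C(C)(C)O)O1 | intermediate
4 | 2-[(2R,5R)-5-methyl-5-vinyltetrahydrofuran-2-yl]propan-2-yl phosphorodichloridate | C=C[C@@]1(C)CC[C@H](C(C)(C)OP(=O)(Cl)Cl)O1 | intermediate
5 | (2R,5R)-2-methyl-5-(prop-1-en-2-yl)-2-vinyltetrahydrofuran | C=C[C@@]1(C)CC[C@H](C(C)=C)O1 | intermediate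
6 | (2R,5R)-2-methyl-5-(2-methyloxiran-2-yl)-2-vinyltetrahydrofuran (both epimers at the oxirane carbon) | C=C[C@@]1(C)CC[C@H](C2(C)CO2)O1 | intermediate
7 | 1-[(2R,5R)-5-methyl-5-vinyltetrahydrofuran-2-yl]ethan-1-one | C=C[C@@]1(C)CC[C@H](C(C)=O)O1 | intermediate
8 | (3-bromopropyl)triphenylphosphonium bromide | [Br-].BrCCC[P+](c1ccccc1)(c1ccccc1)c1ccccc1 | starting material
9 | cyclopropyltriphenylphosphonium bromide | [Br-].C1CC1[P+](c1ccccc1)(c1ccccc1)c1ccccc1 | intermediate
10 | cyclopropylidenetriphenylphosphorane | C1CC1=P(c1ccccc1)(c1ccccc1)c1ccccc1 | intermediate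
11 | (2R,5R)-5-(1-cyclopropylideneethyl)-2-methyl-2-vinyltetrahydrofuran | C=C[C@@]1(C)CC[C@H](C(C)=C2CC2)O1 | intermediate
12 | (2R)-2-methyl-2-[(2R,5R)-5-methyl-5-vinyltetrahydrofuran-2-yl]-1-oxaspiro[2.2]pentane | C=C[C@@]1(C)CC[C@H]([C@@]2(C)OC23CC3)O1 | intermediate
13 | (2S)-2-methyl-2-[(2R,5R)-5-methyl-5-vinyltetrahydrofuran-2-yl]cyclobutan-1-one | C=C[C@@]1(C)CC[C@H]([C@]2(C)CCC2=O)O1 | intermediate
14 | (5S)-5-methyl-5-[(2R,5R)-5-methyl-5-vinyltetrahydrofuran-2-yl]dihydrofuran-2(3H)-one | C=C[C@@]1(C)CC[C@H]([C@]2(C)CCC(=O)O2)O1 | intermediate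
15 | 3-furaldehyde | O=Cc1ccoc1 | starting material
16 | 3-vinylfuran | C=Cc1ccoc1 | intermediate
17 | pent-1-en-4-yne | C#CCC=C | starting material
18 | dimethyl[(1E)-2-methylpenta-1,4-dien-1-yl]alane | C=CC/C(C)=C/[Al](C)C | intermediate
19 | (1E)-1-iodo-2-methylpenta-1,4-diene | C=CC/C(C)=C/I | intermediate
20 | 9-[2-(furan-3-yl)ethyl]-9-borabicyclo[3.3.1]nonane | B1(CCc2ccoc2)C2CCCC1CCC2 | intermediate
21 | 3-[(3E)-4-methylhepta-3,6-dien-1-yl]furan | C=CC/C(C)=C/CCc1ccoc1 | intermediate
22 | (5S)-5-[(2R,5R)-5-[(1E,4E)-7-(furan-3-yl)-4-methylhepta-1,4-dien-1-yl]-5-methyltetrahydrofuran-2-yl]-5-methyldihydrofuran-2(3H)-one | C/C(=C\CCc1ccoc1)C/C=C/[C@@]1(C)CC[C@H]([C@]2(C)CCC(=O)O2)O1 | target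

**Step count**

Total: 12 steps. Longest linear sequence: 9 steps (steps 1 to 8 and step 12, from (R)-linalool); the diene 21 takes 3 steps (9 to 11).

**Steps most likely to fail**

Step 7. The oxirane C–O bond may ionise ahead of bond migration. An open cation could then be intercepted by a hydride shift from A-C5 (giving a ring-stabilised oxocarbenium ion) or lose its configurational memory, which would erode the relay of configuration to B-C5. The fallback builds B-C5 by carbonyl addition instead of rearrangement; it sets out from ketone 7 and returns to the route at lactone 14. Kinetic deprotonation of the methyl group with LiN(iPr)2 in THF at −78 °C gives lithium 1-[(2R,5R)-5-methyl-5-vinyltetrahydrofuran-2-yl]ethen-1-olate F1. Alkylation with ethyl iodoacetate gives ethyl 4-[(2R,5R)-5-methyl-5-vinyltetrahydrofuran-2-yl]-4-oxobutanoate F2. MeMgBr in CH2Cl2–Et2O at −78 °C should add to the ketone under chelation control, with magnesium bridging the carbonyl oxygen and A-O1 and methyl entering from the face of the A-C5 hydrogen. This gives ethyl (4S)-4-hydroxy-4-[(2R,5R)-5-methyl-5-vinyltetrahydrofuran-2-yl]pentanoate F3, which lactonises to 14 on warming or with a trace of TsOH, ethanol being lost.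

Step 6. Facial selectivity may be poor: the catalyst must tell methyl from the tetrahydrofuranyl group on a tetrasubstituted alkene whose other terminus is symmetric, and it may work against the intrinsic bias of the allylic stereocentre. The preceding Wittig step also carries a risk of enolisation and epimerisation at A-C5. The fallback sets out from ketone 7 and returns at oxaspiropentane 12, bypassing step 5 as well. Cyclopropyldiphenylsulfonium tetrafluoroborate and KOH in DMSO at room temperature generate diphenylsulfonium cyclopropylide F4. The ylide adds to the carbonyl group, and the alkoxide then displaces diphenyl sulfide at the cyclopropane carbon to close the oxirane. Stereocontrol shifts from alkene face selection to Felkin–Anh addition with the A-C5–O bond anti to the incoming ylide, a sense predicted to give the same R oxirane carbon.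

Step 12. Initiation at the vinyl group on the fully substituted A-C2 may be sluggish, homodimerisation may consume the diene, and the skipped diene may isomerise into conjugation. The fallback is a Julia–Kocienski olefination; it sets out from lactone 14 and diene 21 and returns at target 22. Ozonolysis of the vinyl group of 14 (O3, CH2Cl2, −78 °C; Me2S) gives (2R,5R)-2-methyl-5-[(2S)-2-methyl-5-oxotetrahydrofuran-2-yl]tetrahydrofuran-2-carbaldehyde F5, an aldehyde on a quaternary carbon that cannot epimerise. Hydroboration of the terminal alkene of 21 with 9-BBN gives 9-[(3E)-6-(furan-3-yl)-3-methylhex-3-en-1-yl]-9-borabicyclo[3.3.1]nonane F6, which NaOH and H2O2 oxidise to (3E)-6-(furan-3-yl)-3-methylhex-3-en-1-ol F7. Mitsunobu reaction with 1-phenyl-1H-tetrazole-5-thiol (PPh3, diisopropyl azodicarboxylate) gives 5-{[(3E)-6-(furan-3-yl)-3-methylhex-3-en-1-yl]sulfanyl}-1-phenyl-1H-tetrazole F8. Oxidation with H2O2 and (NH4)6Mo7O24 gives 5-{[(3E)-6-(furan-3-yl)-3-methylhex-3-en-1-yl]sulfonyl}-1-phenyl-1H-tetrazole F9. Olefination of F5 with F9 (KN(SiMe3)2, DME, −60 °C) should then form the 1E alkene of 22.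

**Further compounds**

F1 | step 7 | lithium 1-[(2R,5R)-5-methyl-5-vinyltetrahydrofuran-2-yl]ethen-1-olate | [Li+].C=C[C@@]1(C)CC[C@H](C(=C)[O-])O1
F2 | step 7 | ethyl 4-[(2R,5R)-5-methyl-5-vinyltetrahydrofuran-2-yl]-4-oxobutanoate | C=C[C@@]1(C)CC[C@H](C(=O)CCC(=O)OCC)O1
F3 | step 7 | ethyl (4S)-4-hydroxy-4-[(2R,5R)-5-methyl-5-vinyltetrahydrofuran-2-yl]pentanoate | C=C[C@@]1(C)CC[C@H]([C@@](C)(O)CCC(=O)OCC)O1
F4 | step 6 | diphenylsulfonium cyclopropylide | C1C[C-]1[S+](c1ccccc1)c1ccccc1
F5 | step 12 | (2R,5R)-2-methyl-5-[(2S)-2-methyl-5-oxotetrahydrofuran-2-yl]tetrahydrofuran-2-carbaldehyde | O=C[C@@]1(C)CC[C@H]([C@]2(C)CCC(=O)O2)O1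
F6 | step 12 | 9-[(3E)-6-(furan-3-yl)-3-methylhex-3-en-1-yl]-9-borabicyclo[3.3.1]nonane | B1(CC/C(C)=C/CCc2ccoc2)C2CCCC1CCC2
F7 | step 12 | (3E)-6-(furan-3-yl)-3-methylhex-3-en-1-ol | OCC/C(C)=C/CCc1ccoc1
F8 | step 12 | 5-{[(3E)-6-(furan-3-yl)-3-methylhex-3-en-1-yl]sulfanyl}-1-phenyl-1H-tetrazole | C(C/C(C)=C/CCc1ccoc1)Sc1nnnn1-c1ccccc1
F9 | step 12 | 5-{[(3E)-6-(furan-3-yl)-3-methylhex-3-en-1-yl]sulfonyl}-1-phenyl-1H-tetrazole | O=S(=O)(CC/C(C)=C/CCc1ccoc1)c1nnnn1-c1ccccc1
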